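The pyranone ring C is disconnected at C4a–C4, C8a–O1 and O1–C2, which reduces the flavonol to a ring A aryne and an arylpropiolic acid. The step exploits that C4a and C8a are adjacent ring A carbons carrying the C4 carbonyl and O1, while C5, C6, C7 and C8 can all be carried as methoxy groups, so 3,4,5,6-tetramethoxybenzyne is symmetric and either orientation gives the same flavone. In one operation the fully substituted ring A is attached to both C4 and O1 and ring C is closed. The precursors are a hexasubstituted 2-(trimethylsilyl)aryl triflate and a benzyl-protected arylpropiolic acid; C3 hydroxylation and one Lewis-acid deprotection finish the synthesis.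

Key step: step 7

Remark: the target has no stereocentre and no stereogenic double bond, so no stereocontrol is needed; flavonoid numbering (O1, C2 to C8a, primed locants for ring B) is used throughout.

Step 1
Reactants: 1 1,2,3,4-tetramethoxybenzene
Product: 4 2,3,4,5-tetramethoxyphenol, via aryllithium 2 (not isolated), via dimethyl arylboronate 3 (not isolated)
Conditions: n-BuLi, TMEDA, THF, 0 °C to rt; B(OMe)3, −78 °C to rt; AcOH, 30% aq H2O2, 0 °C to rt
Reagents that add atoms: hydrogen peroxide, OO
Why: Directed ortho-metalation places lithium next to a methoxy group at one of the two equivalent ring C–H positions, and borylation followed by peroxide oxidation (1,2-aryl shift from boron to oxygen) should convert the aryllithium into the phenol.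

Step 2
Reactants: 4 2,3,4,5-tetramethoxyphenol
Product: 5 2-bromo-3,4,5,6-tetramethoxyphenol
Conditions: NBS (1.0 equiv), CH2Cl2, −40 °C to 0 °C, dark
Reagents that add atoms: N-bromosuccinimide, O=C1CCC(=O)N1Br
Why: Electrophilic aromatic bromination: C6 is the only ring C–H of 4 and lies ortho to the free hydroxyl, so one equivalent of NBS at low temperature should brominate there before oxidation of the electron-rich phenol to a quinone sets in.

Step 3
Reactants: 5 2-bromo-3,4,5,6-tetramethoxyphenol
Product: 8 2,3,4,5-tetramethoxy-6-(trimethylsilyl)phenyl trifluoromethanesulfonate, via aryl trimethylsilyl ether 6 (not isolated), via lithium 2-silylphenoxide 7 (not isolated)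
Conditions: HMDS, THF, reflux, then evaporation; n-BuLi, THF, −100 °C to −78 °C; Tf2O, −100 °C to rt
Reagents that add atoms: hexamethyldisilazane, C[Si](C)(C)N[Si](C)(C)C; trifluoromethanesulfonic anhydride, O=S(=O)(OS(=O)(=O)C(F)(F)F)C(F)(F)F
Why: Silylation of the phenol followed by bromine–lithium exchange triggers a retro-Brook 1,3-shift of the trimethylsilyl group from oxygen to the lithiated carbon, and the resulting phenoxide is trapped by Tf2O, the standard entry to ortho-silylaryl triflates.

Step 4
Reactants: 9 2,5-dihydroxybenzaldehyde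
Product: 10 2,5-bis(benzyloxy)benzaldehyde
Conditions: BnBr (2.4 equiv), K2CO3, DMF, 60 °C
Reagents that add atoms: benzyl bromide, BrCc1ccccc1
Why: Williamson ether synthesis: both phenoxides of 9 are benzylated by SN2 displacement on benzyl bromide, the aldehyde being inert to K2CO3 in DMF.

Step 5
Reactants: 10 2,5-bis(benzyloxy)benzaldehyde
Product: 11 1,4-bis(benzyloxy)-2-(2,2-dibromoethenyl)benzene
Conditions: CBr4 (2 equiv), PPh3 (4 equiv), CH2Cl2, 0 °C
Reagents that add atoms: carbon tetrabromide, BrC(Br)(Br)Br
Why: First stage of the Corey–Fuchs reaction: the ylide Ph3P=CBr2 formed from CBr4 and PPh3 olefinates the aldehyde in a Wittig-type reaction, and the benzyl ethers are untouched.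

Step 6
Reactants: 11 1,4-bis(benzyloxy)-2-(2,2-dibromoethenyl)benzene
Product: 14 3-[2,5-bis(benzyloxy)phenyl]prop-2-ynoic acid, via lithium acetylide 12 (not isolated), via lithium propiolate 13 (not isolated)
Conditions: n-BuLi (2.2 equiv), THF, −78 °C to 0 °C; CO2, −78 °C to rt; aq HCl
Reagents that add atoms: carbon dioxide, O=C=O
Why: Second stage of the Corey–Fuchs reaction: bromine–lithium exchange, Fritsch–Buttenberg–Wiechell 1,2-shift with loss of LiBr and deprotonation by the second equivalent of n-BuLi give acetylide 12, which is carboxylated by CO2 and protonated on work-up.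

Step 7
Reactants: 8 2,3,4,5-tetramethoxy-6-(trimethylsilyl)phenyl trifluoromethanesulfonate (1.5 equiv); 14 3-[2,5-bis(benzyloxy)phenyl]prop-2-ynoic acid
Product: 17 2-[2,5-bis(benzyloxy)phenyl]-5,6,7,8-tetramethoxy-4H-chromen-4-one, via tetramethoxybenzyne 15 (not isolated), via o-hydroxyaryl ynone 16 (not isolated)
Conditions: CsF (4 equiv), THF, 125 °C, sealed tube
Reagents that add atoms: none
Why: Fluoride attacks silicon and expels triflate to give the symmetric aryne 15, to which the cesium carboxylate of 14 adds through oxygen; the resulting ortho-acyloxy aryl anion attacks its own ester carbonyl through a four-membered tetrahedral intermediate that collapses with C–O cleavage to the phenoxide of ynone 16, so that C4a–C4 and C8a–O1 are formed. The phenoxide then closes ring C by 6-endo-dig oxa-Michael addition to the β-carbon of the ynone (O1–C2), and the proton of the acid ends up on C3. The closest known reaction type is the fluoride-induced insertion of arynes into the C–O bond of carboxylic acids, which with arylpropiolic acids is known to deliver flavones directly. No stereocentre is formed. Regioselectivity of the aryne addition is not an issue, because both aryne carbons of 15 are flanked by methoxy groups and are equivalent. The 6-endo closure should be preferred over 5-exo closure to an aurone because the phenoxide attacks the electrophilic β-carbon of the ynone under basic, equilibrating conditions, and the high temperature favours intramolecular acyl transfer over protonation of the aryl anion.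

Step 8
Reactants: 17 2-[2,5-bis(benzyloxy)phenyl]-5,6,7,8-tetramethoxy-4H-chromen-4-one
Product: 20 2-[2,5-bis(benzyloxy)phenyl]-3-hydroxy-5,6,7,8-tetramethoxy-4H-chromen-4-one, via 3-lithioflavone 18 (not isolated), via 3-boronate ester 19 (not isolated)
Conditions: LiN(i-Pr)2 (1.3 equiv), THF, −78 °C; B(OMe)3, −78 °C to 0 °C; AcOH, 30% aq H2O2, 0 °C to rt
Reagents that add atoms: hydrogen peroxide, OO
Why: The C3–H of a flavone, flanked by the C4 carbonyl and the C2 enol-ether carbon, is removed selectively by LiN(i-Pr)2 at −78 °C (known C3 lithiation of flavones), and borate trapping followed by oxidative 1,2-migration from boron to oxygen installs the 3-hydroxyl while benzyl and methyl ethers stay intact.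

Step 9
Reactants: 20 2-[2,5-bis(benzyloxy)phenyl]-3-hydroxy-5,6,7,8-tetramethoxy-4H-chromen-4-one
Product: 21 2-(2,5-dihydroxyphenyl)-3,5-dihydroxy-6,7,8-trimethoxy-4H-chromen-4-one (target)
Conditions: BCl3 (6 equiv), pentamethylbenzene (6 equiv), CH2Cl2, −78 °C to 0 °C; then MeOH, aq HCl
Reagents that add atoms: none
Why: Lewis-acid ether cleavage: BCl3 removes both benzyl ethers at low temperature with pentamethylbenzene trapping the benzyl cation by Friedel–Crafts alkylation, and on warming boron chelated between the C4 carbonyl and the peri O5 activates only the 5-methyl ether toward chloride, so the 6-, 7- and 8-methoxy groups, which cannot chelate, should remain.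

Compound list
1 | 1,2,3,4-tetramethoxybenzene | COc1ccc(OC)c(OC)c1OC | starting material
2 | (2,3,4,5-tetramethoxyphenyl)lithium | [Li]c1cc(OC)c(OC)c(OC)c1OC | intermediate (not isolated)
3 | dimethyl (2,3,4,5-tetramethoxyphenyl)boronate | COB(OC)c1cc(OC)c(OC)c(OC)c1OC | intermediate (not isolated)
4 | 2,3,4,5-tetramethoxyphenol | COc1cc(O)c(OC)c(OC)c1OC | intermediate
5 | 2-bromo-3,4,5,6-tetramethoxyphenol | COc1c(OC)c(OC)c(Br)c(O)c1OC | intermediate
6 | (2-bromo-3,4,5,6-tetramethoxyphenoxy)trimethylsilane | COc1c(OC)c(OC)c(Br)c(O[Si](C)(C)C)c1OC | intermediate (not isolated)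
7 | lithium 2,3,4,5-tetramethoxy-6-(trimethylsilyl)phenoxide | [Li+].[O-]c1c(OC)c(OC)c(OC)c(OC)c1[Si](C)(C)C | intermediate (not isolated)
8 | 2,3,4,5-tetramethoxy-6-(trimethylsilyl)phenyl trifluoromethanesulfonate | COc1c(OC)c(OC)c(OS(=O)(=O)C(F)(F)F)c([Si](C)(C)C)c1OC | intermediate (aryne precursor of the key step)
9 | 2,5-dihydroxybenzaldehyde | O=Cc1cc(O)ccc1O | starting material
10 | 2,5-bis(benzyloxy)benzaldehyde | O=Cc1cc(OCc2ccccc2)ccc1OCc1ccccc1 | intermediate
11 | 1,4-bis(benzyloxy)-2-(2,2-dibromoethenyl)benzene | BrC(Br)=Cc1cc(OCc2ccccc2)ccc1OCc1ccccc1 | intermediate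
12 | {[2,5-bis(benzyloxy)phenyl]ethynyl}lithium | [Li]C#Cc1cc(OCc2ccccc2)ccc1OCc1ccccc1 | intermediate (not isolated)
13 | lithium 3-[2,5-bis(benzyloxy)phenyl]prop-2-ynoate | [Li+].[O-]C(=O)C#Cc1cc(OCc2ccccc2)ccc1OCc1ccccc1 | intermediate (not isolated)
14 | 3-[2,5-bis(benzyloxy)phenyl]prop-2-ynoic acid | OC(=O)C#Cc1cc(OCc2ccccc2)ccc1OCc1ccccc1 | intermediate (acid partner of the key step)
15 | 3,4,5,6-tetramethoxybenzyne | COC1=C(OC)C(OC)=C(OC)C#C1 | intermediate (not isolated)
16 | 3-[2,5-bis(benzyloxy)phenyl]-1-(2-hydroxy-3,4,5,6-tetramethoxyphenyl)prop-2-yn-1-one | COc1c(OC)c(OC)c(C(=O)C#Cc2cc(OCc3ccccc3)ccc2OCc2ccccc2)c(O)c1OC | intermediate (not isolated, present as its cesium phenoxide)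
17 | 2-[2,5-bis(benzyloxy)phenyl]-5,6,7,8-tetramethoxy-4H-chromen-4-one | COc1c(OC)c(OC)c2c(=O)cc(-c3cc(OCc4ccccc4)ccc3OCc3ccccc3)oc2c1OC | intermediate (product of the key step)
18 | {2-[2,5-bis(benzyloxy)phenyl]-5,6,7,8-tetramethoxy-4-oxo-4H-chromen-3-yl}lithium | COc1c(OC)c(OC)c2c(=O)c([Li])c(-c3cc(OCc4ccccc4)ccc3OCc3ccccc3)oc2c1OC | intermediate (not isolated)
19 | dimethyl {2-[2,5-bis(benzyloxy)phenyl]-5,6,7,8-tetramethoxy-4-oxo-4H-chromen-3-yl}boronate | COB(OC)c1c(-c2cc(OCc3ccccc3)ccc2OCc2ccccc2)oc2c(OC)c(OC)c(OC)c(OC)c2c1=O | intermediate (not isolated)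
20 | 2-[2,5-bis(benzyloxy)phenyl]-3-hydroxy-5,6,7,8-tetramethoxy-4H-chromen-4-one | COc1c(OC)c(OC)c2c(=O)c(O)c(-c3cc(OCc4ccccc4)ccc3OCc3ccccc3)oc2c1OC | intermediate
21 | 2-(2,5-dihydroxyphenyl)-3,5-dihydroxy-6,7,8-trimethoxy-4H-chromen-4-one | COc1c(OC)c(O)c2c(=O)c(O)c(-c3cc(O)ccc3O)oc2c1OC | target

Total step count: 9.
Longest linear sequence: 6 steps (steps 1, 2, 3, 7, 8, 9; the acid branch, steps 4, 5, 6, 7, 8, 9, is equally long).

Steps most likely to fail

Step 7. The aryl anion may be protonated before acyl transfer, so that only O-arylation of the acid occurs. The propiolate may decarboxylate at 125 °C. Closure may also take the wrong course, either 5-exo to an aurone or conjugate attack by the aryl carbon. The fallback builds ring C by the chalcone route; it sets out from phenol 4 and aldehyde 10 and comes back to the route at flavone 17. Phenol 4 would be C-acetylated at its single free ring position with AcOH and BF3·OEt2 (Friedel–Crafts ortho-acylation) to give 1-(2-hydroxy-3,4,5,6-tetramethoxyphenyl)ethanone F1. Claisen–Schmidt condensation of this ketone with 10 (KOH, EtOH, rt) should give (E)-3-[2,5-bis(benzyloxy)phenyl]-1-(2-hydroxy-3,4,5,6-tetramethoxyphenyl)prop-2-en-1-one F2. Oxidative cyclisation with catalytic iodine in DMSO at 120 °C, the usual choice for chalcones bearing a 6'-methoxy group, should then give 17.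

Step 9. Demethylation may run on to the 6-methoxy group once O5 carries boron. Cleavage at O5 may stay incomplete because the 3-hydroxyl ties up the C4 carbonyl in a five-membered boron chelate. Benzyl cations may alkylate the electron-rich ring B. The fallback separates the two deprotections; it sets out from 20 and comes back at target 21. Hydrogenolysis (H2, Pd/C, EtOAc/MeOH, rt) should remove both benzyl groups and give 2-(2,5-dihydroxyphenyl)-3-hydroxy-5,6,7,8-tetramethoxy-4H-chromen-4-one F4. Chelation-controlled mono-demethylation with anhydrous AlCl3 in MeCN at rt, followed by warm dilute HCl, should then cleave only the peri 5-methyl ether and give 21.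

Step 8. Deprotonation may be incomplete or unselective (attack of the amide on the pyranone, benzylic deprotonation of the 2'-benzyl ether), or the 3-boronate may protodeboronate before it is oxidised. The fallback oxidises the C2–C3 double bond directly; it sets out from 17 and comes back at 20. Epoxidation with dimethyldioxirane in acetone/CH2Cl2 at 0 °C should give 2-[2,5-bis(benzyloxy)phenyl]-2,3-epoxy-5,6,7,8-tetramethoxychroman-4-one F3 (racemic, cis-fused). Catalytic p-TsOH in CH2Cl2 should open the epoxide at C2 and, after loss of the C3 proton, give flavonol 20.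

Further compounds
F1 | step 7 | 1-(2-hydroxy-3,4,5,6-tetramethoxyphenyl)ethanone | CC(=O)c1c(O)c(OC)c(OC)c(OC)c1OC
F2 | step 7 | (E)-3-[2,5-bis(benzyloxy)phenyl]-1-(2-hydroxy-3,4,5,6-tetramethoxyphenyl)prop-2-en-1-one | COc1c(OC)c(OC)c(C(=O)/C=C/c2cc(OCc3ccccc3)ccc2OCc2ccccc2)c(O)c1OC
F3 | step 8 | 2-[2,5-bis(benzyloxy)phenyl]-2,3-epoxy-5,6,7,8-tetramethoxychroman-4-one (racemic, cis-fused; one enantiomer drawn) | COc1c(OC)c(OC)c2C(=O)[C@H]3O[C@@]3(c4cc(OCc5ccccc5)ccc4OCc4ccccc4)Oc2c1OC
F4 | step 9 | 2-(2,5-dihydroxyphenyl)-3-hydroxy-5,6,7,8-tetramethoxy-4H-chromen-4-one | COc1c(OC)c(OC)c2c(=O)c(O)c(-c3cc(O)ccc3O)oc2c1OC
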